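**Strategy.** Lactone numbering: C1 carbonyl to C13 carbinol carbon. The 14-membered ring contains the homoallylic alcohol array C8=C9(CH3)–C10H2–C11H(OH), the retron of a reductive alkyne–epoxide coupling. Everything rests on disconnecting C9–C10: an open-chain ester carrying a methyl-capped alkyne (C8≡C9) on the acyl arm and a terminal epoxide (C10–C11) on the alkoxy arm is closed by nickel catalysis with Et3B. One operation forms the macrocycle, sets the E-trisubstituted C8=C9 alkene by syn hydroalkylation and unveils the C11 hydroxyl with the configuration stored in the epoxide, driven by epoxide strain. The isomerisation-prone C3 carboxymethyl group is carried as a silyl-protected 2-hydroxyethyl group and oxidised last.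

Key step: step 15

Remark (assumption): the BINOL/Ti(OiPr)4 allylation is taken to follow its usual sense, (R)-BINOL delivering allyl to the Re face and (S)-BINOL to the Si face of the aldehyde.

**Alcohol arm (C10–C15 and nonyl chain)**

Step 1
Reactants: 1 decanal
Product: 2 (4S)-tridec-1-en-4-ol
Conditions: allylSnBu3, (R)-BINOL (10 mol %), Ti(OiPr)4 (10 mol %), 4 Å MS, CH2Cl2, −20 °C; aq. NaHCO3
Reagents that add atoms: allyltributylstannane, C=CC[Sn](CCCC)(CCCC)CCCC
Why: Keck asymmetric allylation; the (R)-BINOL–titanium Lewis acid directs allyl transfer to the Re face of the aldehyde and so sets C15 as S.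

Step 2
Reactants: 2 (4S)-tridec-1-en-4-ol
Product: 3 tert-butyldimethyl{[(4S)-tridec-1-en-4-yl]oxy}silane
Conditions: TBSCl, imidazole, DMF, rt
Reagents that add atoms: tert-butyldimethylsilyl chloride, CC(C)(C)[Si](C)(C)Cl
Why: Imidazole-promoted silylation masks C15–OH so that only C13–OH is free for the later acylation.

Step 3
Reactants: 3 tert-butyldimethyl{[(4S)-tridec-1-en-4-yl]oxy}silane
Product: 5 (3S)-3-[(tert-butyldimethylsilyl)oxy]dodecanal, via ozonide 4 (not isolated)
Conditions: O3, CH2Cl2, −78 °C; then PPh3, −78 °C to rt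
Reagents that add atoms: ozone, [O-][O+]=O
Why: Ozonolysis with reductive work-up cleaves the terminal alkene to the β-silyloxy aldehyde without touching the stereocentre.

Step 4
Reactants: 5 (3S)-3-[(tert-butyldimethylsilyl)oxy]dodecanal
Product: 6 (4S,6S)-6-[(tert-butyldimethylsilyl)oxy]pentadec-1-en-4-ol
Conditions: allylSnBu3, (S)-BINOL (20 mol %), Ti(OiPr)4 (20 mol %), 4 Å MS, CH2Cl2, −20 °C; aq. NaHCO3
Reagents that add atoms: allyltributylstannane, C=CC[Sn](CCCC)(CCCC)CCCC
Why: Second Keck allylation; the (S)-BINOL–titanium catalyst should override the weak bias of the β-silyloxy aldehyde and add allyl to the Si face, setting C13 anti to C15.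

Step 5
Reactants: 6 (4S,6S)-6-[(tert-butyldimethylsilyl)oxy]pentadec-1-en-4-ol
Product: 7 tert-butyl (4S,6S)-6-[(tert-butyldimethylsilyl)oxy]pentadec-1-en-4-yl carbonate
Conditions: Boc2O, DMAP (cat.), MeCN, rt
Reagents that add atoms: di-tert-butyl dicarbonate, CC(C)(C)OC(=O)OC(=O)OC(C)(C)C
Why: DMAP-catalysed acylation installs the carbonate that serves as the internal oxygen nucleophile in the next step.

Step 6
Reactants: 7 tert-butyl (4S,6S)-6-[(tert-butyldimethylsilyl)oxy]pentadec-1-en-4-yl carbonate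
Product: 8 (4R,6S)-6-{(2S)-2-[(tert-butyldimethylsilyl)oxy]undecyl}-4-(iodomethyl)-1,3-dioxan-2-one (cis)
Conditions: IBr, toluene, −85 °C; aq. Na2S2O3
Reagents that add atoms: iodine monobromide, IBr
Why: Iodocarbonate cyclisation (6-exo iodocyclisation with loss of the tert-butyl cation); the chair-like transition state with both substituents equatorial should give the cis-4,6-dioxanone and so set C11 syn to C13.

Step 7
Reactants: 8 (4R,6S)-6-{(2S)-2-[(tert-butyldimethylsilyl)oxy]undecyl}-4-(iodomethyl)-1,3-dioxan-2-one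
Product: 9 (2S,4S)-4-[(tert-butyldimethylsilyl)oxy]-1-[(2R)-oxiran-2-yl]tridecan-2-ol
Conditions: K2CO3, MeOH, rt
Reagents that add atoms: none
Why: Methanolysis of the cyclic carbonate frees the C11 alkoxide, which displaces iodide (3-exo-tet) to the terminal epoxide without touching the C11–O bond and leaves C13–OH free.

**Acyl head (C1–C3 and side chain)**

Step 8
Reactants: 10 but-3-yn-1-ol
Product: 11 (but-3-yn-1-yloxy)(tert-butyl)diphenylsilane
Conditions: TBDPSCl, imidazole, DMF, rt
Reagents that add atoms: tert-butyl(chloro)diphenylsilane, CC(C)(C)[Si](Cl)(c1ccccc1)c1ccccc1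
Why: Silylation; the TBDPS ether is chosen because it should survive the hot acetic acid of step 10.

Step 9
Reactants: 11 (but-3-yn-1-yloxy)(tert-butyl)diphenylsilane
Product: 13 5-[(tert-butyldiphenylsilyl)oxy]pent-2-ynoic acid, via lithium acetylide 12 (not isolated)
Conditions: n-BuLi, THF, −78 °C; CO2 (g), −78 °C to 0 °C; 1 M HCl
Reagents that add atoms: carbon dioxide, O=C=O
Why: Deprotonation of the terminal alkyne and carboxylation of the acetylide give the ynoic acid directly.

Step 10
Reactants: 13 5-[(tert-butyldiphenylsilyl)oxy]pent-2-ynoic acid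
Product: 14 (2Z)-5-[(tert-butyldiphenylsilyl)oxy]-3-iodopent-2-enoic acid
Conditions: NaI, AcOH, 70 °C
Reagents that add atoms: sodium iodide, [Na+].[I-]
Why: Conjugate hydroiodination; iodide adds to C3 and protonation occurs anti, giving the Z-iodide (iodine cis to CO2H) that fixes the later C2=C3 geometry.

**C4–C9 unit**

Step 11
Reactants: 15 (2E)-1,4-dibromobut-2-ene (3 equiv); 16 prop-1-yn-1-ylmagnesium bromide
Product: 17 (2E)-1-bromohept-2-en-5-yne
Conditions: CuBr·SMe2 (5 mol %), THF, −30 °C to 0 °C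
Reagents that add atoms: none
Why: Copper-catalysed SN2 alkynylation of the primary allylic bromide; excess dibromide limits double substitution and the E-alkene is untouched.

**Assembly and ring closure**

Step 12
Reactants: 9 (2S,4S)-4-[(tert-butyldimethylsilyl)oxy]-1-[(2R)-oxiran-2-yl]tridecan-2-ol; 14 (2Z)-5-[(tert-butyldiphenylsilyl)oxy]-3-iodopent-2-enoic acid
Product: 18 (2S,4S)-4-[(tert-butyldimethylsilyl)oxy]-1-[(2R)-oxiran-2-yl]tridecan-2-yl (2Z)-5-[(tert-butyldiphenylsilyl)oxy]-3-iodopent-2-enoate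
Conditions: DCC, DMAP (10 mol %), CH2Cl2, 0 °C to rt
Reagents that add atoms: none
Why: Steglich esterification with retention at C13; the ester bond is made while the acid still lacks the skipped unsaturation that could isomerise on carboxyl activation.

Step 13
Reactants: 18 the (2Z)-3-iodopent-2-enoate of step 12
Product: 19 (2S,4S)-4-[(tert-butyldimethylsilyl)oxy]-1-[(2R)-oxiran-2-yl]tridecan-2-yl (2Z)-5-[(tert-butyldiphenylsilyl)oxy]-3-(trimethylstannyl)pent-2-enoate
Conditions: (Me3Sn)2, Pd(PPh3)4 (5 mol %), toluene, 80 °C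
Reagents that add atoms: hexamethylditin, C[Sn](C)(C)[Sn](C)(C)C
Why: Palladium-catalysed stannylation of the alkenyl iodide (oxidative addition, Sn–Sn transmetalation, reductive elimination) with retention of geometry; the internal alkyl alkyne is absent at this stage and the epoxide is inert.

Step 14
Reactants: 19 the (2Z)-3-(trimethylstannyl)pent-2-enoate of step 13; 17 (2E)-1-bromohept-2-en-5-yne
Product: 20 (2S,4S)-4-[(tert-butyldimethylsilyl)oxy]-1-[(2R)-oxiran-2-yl]tridecan-2-yl (2E,5E)-3-{2-[(tert-butyldiphenylsilyl)oxy]ethyl}deca-2,5-dien-8-ynoate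
Conditions: Pd2(dba)3 (5 mol %), P(2-furyl)3 (20 mol %), THF, 50 °C
Reagents that add atoms: none
Why: Stille coupling of an allylic bromide with an alkenylstannane; the η3-allylpalladium intermediate couples at its primary terminus with retention of both alkene geometries, placing C4 cis to C1.

Step 15
Reactants: 20 the deca-2,5-dien-8-ynoate of step 14
Product: 22 (3E,6E,9E,12S,14S)-14-{(2S)-2-[(tert-butyldimethylsilyl)oxy]undecyl}-4-{2-[(tert-butyldiphenylsilyl)oxy]ethyl}-12-hydroxy-10-methyl-1-oxacyclotetradeca-3,6,9-trien-2-one, via diethylborinate 21 (not isolated)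
Conditions: Ni(cod)2 (20 mol %), PBu3 (40 mol %), Et3B (3 equiv), THF (0.02 M, slow addition of 20), rt; aq. NH4Cl
Reagents that add atoms: none
Why: Zerovalent nickel with PBu3 opens the epoxide at its terminal carbon C10 and the alkyne inserts syn into the Ni–C10 bond to give an oxanickelacycle; Et3B cleaves the Ni–O bond, and β-hydride elimination from the resulting Ni–ethyl group followed by C–H reductive elimination places H on C8 cis to the new C9–C10 bond. The closest known reaction type is the nickel-catalysed reductive coupling of alkynes with epoxides to homoallylic alcohols, which has been used for 14-membered lactone ring closure. The one ring closed is the 14-membered lactone, formed 14-endo-dig at the alkyne with endo opening of the epoxide (C10 and C11 both end up in the ring, the oxygen stays exocyclic). No new stereocentre is created: C11 keeps the configuration of the epoxide because only the C10–O bond breaks, and the E geometry of C8=C9 follows from the syn addition. The step needs bond formation at the methyl-bearing alkyne carbon C9 and not at C8, which the small phosphine (bonding at the less hindered alkyne terminus) and the preference for an endocyclic E-alkene over a 13-membered ring with an exocyclic ethylidene should secure. The enoate cannot engage the alkyne in a competing oxidative cyclisation because the trans C5=C6 unit lies between them, and high dilution suppresses oligomerisation.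

**End game**

Step 16
Reactants: 22 the macrolactone of step 15
Product: 23 (3E,6E,9E,12S,14R)-12-hydroxy-4-(2-hydroxyethyl)-14-[(2S)-2-hydroxyundecyl]-10-methyl-1-oxacyclotetradeca-3,6,9-trien-2-one
Conditions: HF·pyridine, pyridine, THF, 0 °C to rt
Reagents that add atoms: none
Why: Buffered fluoride cleaves both silyl ethers under mildly acidic conditions that should leave the lactone and the skipped triene untouched.

Step 17
Reactants: 23 the triol of step 16
Product: 25 2-[(3E,6E,9E,12S,14R)-12-hydroxy-14-[(2S)-2-hydroxyundecyl]-10-methyl-2-oxo-1-oxacyclotetradeca-3,6,9-trien-4-yl]acetic acid, via aldehyde 24 (not isolated)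
Conditions: TEMPO (20 mol %), PhI(OAc)2 (2.5 equiv), MeCN/pH 7 phosphate buffer (1:1), 0 °C to rt
Reagents that add atoms: water, O
Why: Oxoammonium oxidation (TEMPO/PhI(OAc)2) is selective for the primary alcohol over the two secondary ones and in water carries the aldehyde hydrate on to the acid under near-neutral conditions, so the C2=C3 alkene should not migrate.

**Compound list**

1 | decanal | CCCCCCCCCC=O | starting material
2 | (4S)-tridec-1-en-4-ol | CCCCCCCCC[C@H](O)CC=C | intermediate
3 | tert-butyldimethyl{[(4S)-tridec-1-en-4-yl]oxy}silane | CCCCCCCCC[C@H](O[Si](C)(C)C(C)(C)C)CC=C | intermediate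
4 | ozonide of 3, 3-{(2S)-2-[(tert-butyldimethylsilyl)oxy]undecyl}-1,2,4-trioxolane (both epimers at the ring carbon) | CCCCCCCCC[C@H](O[Si](C)(C)C(C)(C)C)CC1OCOO1 | intermediate
5 | (3S)-3-[(tert-butyldimethylsilyl)oxy]dodecanal | CCCCCCCCC[C@H](O[Si](C)(C)C(C)(C)C)CC=O | intermediate
6 | (4S,6S)-6-[(tert-butyldimethylsilyl)oxy]pentadec-1-en-4-ol | CCCCCCCCC[C@H](O[Si](C)(C)C(C)(C)C)C[C@@H](O)CC=C | intermediate
7 | tert-butyl (4S,6S)-6-[(tert-butyldimethylsilyl)oxy]pentadec-1-en-4-yl carbonate | CCCCCCCCC[C@H](O[Si](C)(C)C(C)(C)C)C[C@@H](OC(=O)OC(C)(C)C)CC=C | intermediate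
8 | (4R,6S)-6-{(2S)-2-[(tert-butyldimethylsilyl)oxy]undecyl}-4-(iodomethyl)-1,3-dioxan-2-one | CCCCCCCCC[C@H](O[Si](C)(C)C(C)(C)C)C[C@@H]1C[C@H](CI)OC(=O)O1 | intermediate
9 | (2S,4S)-4-[(tert-butyldimethylsilyl)oxy]-1-[(2R)-oxiran-2-yl]tridecan-2-ol | CCCCCCCCC[C@H](O[Si](C)(C)C(C)(C)C)C[C@@H](O)C[C@@H]1CO1 | intermediate
10 | but-3-yn-1-ol | C#CCCO | starting material
11 | (but-3-yn-1-yloxy)(tert-butyl)diphenylsilane | C#CCCO[Si](c1ccccc1)(c1ccccc1)C(C)(C)C | intermediate
12 | lithium acetylide of 11 | [Li]C#CCCO[Si](c1ccccc1)(c1ccccc1)C(C)(C)C | intermediate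
13 | 5-[(tert-butyldiphenylsilyl)oxy]pent-2-ynoic acid | OC(=O)C#CCCO[Si](c1ccccc1)(c1ccccc1)C(C)(C)C | intermediate
14 | (2Z)-5-[(tert-butyldiphenylsilyl)oxy]-3-iodopent-2-enoic acid | OC(=O)/C=C(\I)CCO[Si](c1ccccc1)(c1ccccc1)C(C)(C)C | intermediate
15 | (2E)-1,4-dibromobut-2-ene | BrC/C=C/CBr | starting material
16 | prop-1-yn-1-ylmagnesium bromide | CC#C[Mg]Br | starting material
17 | (2E)-1-bromohept-2-en-5-yne | CC#CC/C=C/CBr | intermediate
18 | (2S,4S)-4-[(tert-butyldimethylsilyl)oxy]-1-[(2R)-oxiran-2-yl]tridecan-2-yl (2Z)-5-[(tert-butyldiphenylsilyl)oxy]-3-iodopent-2-enoate | CCCCCCCCC[C@H](O[Si](C)(C)C(C)(C)C)C[C@H](C[C@@H]1CO1)OC(=O)/C=C(\I)CCO[Si](c1ccccc1)(c1ccccc1)C(C)(C)C | intermediate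
19 | (2S,4S)-4-[(tert-butyldimethylsilyl)oxy]-1-[(2R)-oxiran-2-yl]tridecan-2-yl (2Z)-5-[(tert-butyldiphenylsilyl)oxy]-3-(trimethylstannyl)pent-2-enoate | CCCCCCCCC[C@H](O[Si](C)(C)C(C)(C)C)C[C@H](C[C@@H]1CO1)OC(=O)/C=C(\[Sn](C)(C)C)CCO[Si](c1ccccc1)(c1ccccc1)C(C)(C)C | intermediate
20 | (2S,4S)-4-[(tert-butyldimethylsilyl)oxy]-1-[(2R)-oxiran-2-yl]tridecan-2-yl (2E,5E)-3-{2-[(tert-butyldiphenylsilyl)oxy]ethyl}deca-2,5-dien-8-ynoate | CCCCCCCCC[C@H](O[Si](C)(C)C(C)(C)C)C[C@H](C[C@@H]1CO1)OC(=O)/C=C(\C/C=C/CC#CC)CCO[Si](c1ccccc1)(c1ccccc1)C(C)(C)C | intermediate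
21 | O-diethylboryl derivative of 22 at the C12 oxygen (lactone C11) | CCCCCCCCC[C@H](O[Si](C)(C)C(C)(C)C)C[C@@H]1C[C@@H](OB(CC)CC)C/C(C)=C/C/C=C/C/C(CCO[Si](c2ccccc2)(c2ccccc2)C(C)(C)C)=C\C(=O)O1 | intermediate
22 | (3E,6E,9E,12S,14S)-14-{(2S)-2-[(tert-butyldimethylsilyl)oxy]undecyl}-4-{2-[(tert-butyldiphenylsilyl)oxy]ethyl}-12-hydroxy-10-methyl-1-oxacyclotetradeca-3,6,9-trien-2-one | CCCCCCCCC[C@H](O[Si](C)(C)C(C)(C)C)C[C@@H]1C[C@@H](O)C/C(C)=C/C/C=C/C/C(CCO[Si](c2ccccc2)(c2ccccc2)C(C)(C)C)=C\C(=O)O1 | intermediate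
23 | (3E,6E,9E,12S,14R)-12-hydroxy-4-(2-hydroxyethyl)-14-[(2S)-2-hydroxyundecyl]-10-methyl-1-oxacyclotetradeca-3,6,9-trien-2-one | CCCCCCCCC[C@H](O)C[C@@H]1C[C@@H](O)C/C(C)=C/C/C=C/C/C(CCO)=C\C(=O)O1 | intermediate
24 | 2-[(3E,6E,9E,12S,14R)-12-hydroxy-14-[(2S)-2-hydroxyundecyl]-10-methyl-2-oxo-1-oxacyclotetradeca-3,6,9-trien-4-yl]acetaldehyde | CCCCCCCCC[C@H](O)C[C@@H]1C[C@@H](O)C/C(C)=C/C/C=C/C/C(CC=O)=C\C(=O)O1 | intermediate
25 | 2-[(3E,6E,9E,12S,14R)-12-hydroxy-14-[(2S)-2-hydroxyundecyl]-10-methyl-2-oxo-1-oxacyclotetradeca-3,6,9-trien-4-yl]acetic acid | CCCCCCCCC[C@H](O)C[C@@H]1C[C@@H](O)C/C(C)=C/C/C=C/C/C(CC(=O)O)=C\C(=O)O1 | target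

**Step count:** 17 steps in total. Longest linear sequence: 13 steps (1–7, then 12–17, from decanal).

**Steps most likely to fail**

Step 15. The alkyne may insert with the wrong orientation (bond formation at C8, giving a 13-membered ring with an exocyclic ethylidene), and chains may couple with each other instead of cyclising. The fallback fixes the regiochemistry before ring closure by replacing the alkyne with a defined alkenyl bromide and closes the same bond by reductive cross-electrophile coupling, a reaction established between separate partners. It sets out from 17 and 19 and comes back at 22. Bromide 17 is hydrolysed (K2CO3, H2O/acetone) to (2E)-hept-2-en-5-yn-1-ol F1. Hydrozirconation with Cp2Zr(H)Cl (2.5 equiv, equilibrated so that zirconium sits on the methyl-bearing carbon) and quenching with NBS should give (2E,5E)-6-bromohepta-2,5-dien-1-ol F2. Appel bromination (CBr4, PPh3) gives (2E,5E)-1,6-dibromohepta-2,5-diene F3. Stille coupling of F3 with 19 (conditions of step 14), in which only the allylic bromide reacts, gives the seco alkenyl bromide F4, the analogue of 20 with an (E)-C8=C9(Br)CH3 unit in place of the alkyne. Ring closure with NiBr2·diglyme, 2,2'-bipyridine, NaI, Et3N·HCl and Mn powder in DMPU at high dilution, in which iodide opens the epoxide at C10 and the alkenylnickel species captures the C10 radical, should give 22.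

Step 17. The secondary carbinols may be over-oxidised, or the C2=C3 alkene may migrate at the aldehyde stage. The fallback protects, oxidises and then deprotects; it sets out from 22 and comes back at 25. TBSOTf and 2,6-lutidine give the bis-TBS ether F5. NH4F in MeOH removes the primary TBDPS group selectively to give the primary alcohol F6. Dess–Martin periodinane with NaHCO3 gives the aldehyde F7, and Pinnick oxidation (NaClO2, NaH2PO4, 2-methyl-2-butene) gives the acid F8. HF·pyridine then removes both TBS groups to give 25.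

Step 14. Transmetalation of the electron-poor, hindered alkenylstannane may be slow, so that protodestannylation or isomerisation of the skipped enyne takes over on prolonged heating. The fallback reverses the polarity of the coupling; it sets out from 17 and 18 and comes back at 20. Bromide 17 with Bu3SnLi (from Bu3SnH and LiN(iPr)2, THF, −78 °C) gives (2E)-tributyl(hept-2-en-5-yn-1-yl)stannane F9. Stille coupling of F9 with alkenyl iodide 18 (Pd2(dba)3, AsPh3, CuI, DMF, rt) should give 20, with coupling at the less substituted allyl terminus.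

**Further compounds**

F1 | step 15 | (2E)-hept-2-en-5-yn-1-ol | CC#CC/C=C/CO
F2 | step 15 | (2E,5E)-6-bromohepta-2,5-dien-1-ol | C/C(Br)=C\C/C=C/CO
F3 | step 15 | (2E,5E)-1,6-dibromohepta-2,5-diene | C/C(Br)=C\C/C=C/CBr
F4 | step 15 | (2S,4S)-4-[(tert-butyldimethylsilyl)oxy]-1-[(2R)-oxiran-2-yl]tridecan-2-yl (2E,5E,8E)-9-bromo-3-{2-[(tert-butyldiphenylsilyl)oxy]ethyl}deca-2,5,8-trienoate | CCCCCCCCC[C@H](O[Si](C)(C)C(C)(C)C)C[C@H](C[C@@H]1CO1)OC(=O)/C=C(\C/C=C/C/C=C(\C)Br)CCO[Si](c1ccccc1)(c1ccccc1)C(C)(C)C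
F5 | step 17 | 22 with the ring hydroxyl silylated (bis-TBS ether, TBDPS ether retained) | CCCCCCCCC[C@H](O[Si](C)(C)C(C)(C)C)C[C@@H]1C[C@@H](O[Si](C)(C)C(C)(C)C)C/C(C)=C/C/C=C/C/C(CCO[Si](c2ccccc2)(c2ccccc2)C(C)(C)C)=C\C(=O)O1
F6 | step 17 | bis-TBS ether with free 2-hydroxyethyl group | CCCCCCCCC[C@H](O[Si](C)(C)C(C)(C)C)C[C@@H]1C[C@@H](O[Si](C)(C)C(C)(C)C)C/C(C)=C/C/C=C/C/C(CCO)=C\C(=O)O1
F7 | step 17 | bis-TBS ether of aldehyde 24 | CCCCCCCCC[C@H](O[Si](C)(C)C(C)(C)C)C[C@@H]1C[C@@H](O[Si](C)(C)C(C)(C)C)C/C(C)=C/C/C=C/C/C(CC=O)=C\C(=O)O1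
F8 | step 17 | bis-TBS ether of acid 25 | CCCCCCCCC[C@H](O[Si](C)(C)C(C)(C)C)C[C@@H]1C[C@@H](O[Si](C)(C)C(C)(C)C)C/C(C)=C/C/C=C/C/C(CC(=O)O)=C\C(=O)O1
F9 | step 14 | (2E)-tributyl(hept-2-en-5-yn-1-yl)stannane | CC#CC/C=C/C[Sn](CCCC)(CCCC)CCCC
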